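## The problem

The target 16 is a fully oxygenated flavone: a 2-aryl-4H-chromen-4-one with methoxy groups on C5, C6, C7 and C8 of ring A and on C3 of ring C, joined at C2 to a symmetrical 3',5'-dihydroxy-4'-methoxyphenyl ring B. It has no stereocentre, so the task is one of regiochemistry and of keeping eight oxygens in their correct state. Six methyl ethers must stand beside two free phenols at the end, so the ring B hydroxyls need a protecting group that leaves without a Lewis acid, because boron and aluminium halides cleave the peri methoxy group at C5 by chelation to the C4 carbonyl. Ring A is hexasubstituted and very electron rich; its phenolic precursors oxidise easily, and whatever builds it must place five oxygens and one carbon without a positional isomer. The C3 methoxy group is best brought in with the C2–C3 unit, since a finished chromone takes nucleophiles at C2 and opens. The enabling feature is that C4a is the only ring A carbon without oxygen, while the oxygens on C8a (O1) and C6 stand para to each other, so ring A is a masked 2,3,5-trimethoxy-1,4-benzoquinone 5 whose single C–H carbon is C4a and whose carbonyls are the future O1 and C6 oxygens. Acylating that carbon gives a hydroquinone whose two hydroxyls differ by nature: one is chelated to the new ketone (future O1) and one is free (future 6-methoxy group).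

## Retrosynthesis

**16 from 15.** The two ring B O–benzyl bonds are cut first, leading to the dibenzyl ether 15. Benzyl is preferred over silyl, acetal or ester protection because it survives hydroxide, carbonate, hydride and hot iodine/DMSO, and it leaves under neutral hydrogenolysis that touches neither the methyl ethers nor the peri position. The skeleton is unchanged. The forward step must spare the tetrasubstituted C2=C3 bond and the carbonyl.

**15 from 14.** Ring C is opened at O1–C2 with a change of oxidation level, giving the 2'-hydroxy-alpha-methoxychalcone 14. Cutting C2–C1' instead would require a metallated or halogenated chromone that already carries the C3 methoxy group. The O1–C2 cut leaves an open chain with every carbon and oxygen in place. The forward reaction is a 6-endo oxa-Michael closure followed by dehydrogenation.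

**14 from 13.** The O–CH3 bond on the future C6 oxygen is cut, giving the hydroquinone 13. The precursor looks barely simpler, but this cut exposes the retron of a quinone acylation. The forward step must methylate only the hydroxyl that is not chelated to the ketone.

**13 from 5 and 12 (key disconnection).** The C4–C4a bond is cut, leading to quinone 5 and the ring B enal 12. The neighbouring cut at C2–C3 (aldol of an aryl ketone with an aldehyde) would still leave the acylation of ring A to be solved, and a cut at C3–C4 would need a ring A carboxylic acid derivative. The C4–C4a cut divides the molecule into two halves of similar size, uses the only C–H of 5, and in the forward direction forms no by-product. The forward reaction has to deliver an acyl radical from the formyl group of 12 to that one carbon.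

**5 from 4, and 4 from 1.** Quinone 5 is the oxidation product of 2,3,4,5-tetramethoxyphenol 4, whose para methoxy carbon becomes the second carbonyl. Phenol 4 arises from 1,2,3,4-tetramethoxybenzene 1 by forming one C–O bond at either of its two equivalent ring C–H positions, through the aryllithium 2 and the boronate 3. The alternative of formylation followed by peracid oxidation would cost an extra step.

**12 from 9 and 11.** The C2=C3 double bond of the enal is cut by an aldol condensation, giving the non-enolisable aldehyde 9 and methoxyacetaldehyde 11. Compound 11 is released in the flask from its dimethyl acetal 10 and brings the C3 methoxy group with it. The forward step must favour the crossed condensation over self-condensation of 11.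

**9 from 6.** Aldehyde 9 is traced through the benzylic alcohol 8 and the ester 7 to methyl 3,5-dihydroxy-4-methoxybenzoate 6. Compound 6 already has the ring B oxygen pattern with the correct oxygen methylated, so only benzylation and an adjustment of the oxidation level are required.

## Roads not taken

Alternative 1: The cut removes C3 as a one-carbon unit (bonds C2–C3 and C3–C4) and leads to 2-[3,5-bis(benzyloxy)-4-methoxyphenyl]-3,4,5,6,7-pentamethoxy-1-benzofuran A1. In the forward direction dibromocarbene would add across the furan 2,3-bond of A1. Opening of the dibromocyclopropane with loss of bromide, and loss of the O-methyl group from the former furan C3 oxygen, would give 2-[3,5-bis(benzyloxy)-4-methoxyphenyl]-3-bromo-5,6,7,8-tetramethoxy-4H-chromen-4-one A2.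
- Merits: the step is thermal, and carbene ring expansion of benzo-fused five-membered heterocycles is an established reaction type.
- Weak points:
  - The inserted carbon arrives with bromine where the target needs methoxy. A 3-halochromone such as A2 takes alkoxide at C2, with ring opening or contraction, so the exchange would rest on an unproven Ullmann-type methoxylation.
  - The oxygen that A1 carries on C3 is spent to make the C4 carbonyl, so the C3 oxygen is bought twice.
  - The 2,3-bond of A1 is tetrasubstituted and flanked by a peri methoxy group, and the electron-rich ring A is a competing site for the carbene.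
  - A1 itself needs several steps.
- Comparison: this road is better in avoiding light and any question of which hydrogen a radical abstracts. Against that, the chosen plan brings the C3 methoxy group in with enal 12, couples without a by-product, and is shorter by at least the bromide exchange and the benzofuran construction.

Alternative 2: The cut is at C3–C4 and O1–C2. It leads to 5,6,7,8-tetramethoxy-2,2-dimethyl-4H-1,3-benzodioxin-4-one A3 and the enamine 4-{(Z)-1-[3,5-bis(benzyloxy)-4-methoxyphenyl]-2-methoxyethenyl}morpholine A4, whose geometry is immaterial. Irradiation of A3 would release the ketone of its acetonide and a ring A quinoketene. A4 would capture the quinoketene at its methoxy-bearing carbon, and ring closure with loss of the amine would give the flavone 2-[3,5-bis(benzyloxy)-4-methoxyphenyl]-3,5,6,7,8-pentamethoxy-4H-chromen-4-one A5. Compound A5 has the same structure as compound 15 of the chosen route.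
- Merits: this is the most convergent road. A5 is already at the flavone oxidation level, so only debenzylation would remain after the key step. In that respect it is better than the chosen plan, which needs a methylation and an oxidative closure after the coupling before it arrives at the same compound.
- Weak points:
  - Each turnover that forms A5 sets free a secondary amine, which is a far better trap for the quinoketene than the enamine carbon, so salicylamide formation competes.
  - N- or O-acylation of A4 is possible.
  - The short-wavelength light needed for A3 is also absorbed by the styrene-type chromophore of A4.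
  - A3 requires carboxylation of phenol 4 and acetonide formation. A4 requires a ring B methoxymethyl ketone and enamine formation at a hindered carbonyl. These steps consume what is saved later.
- Comparison: the chosen plan offers simpler partners (5 in two steps, 12 in four), a coupling in which all atoms of both partners end up in the product, and regiochemistry fixed by the single C–H of 5.

Alternative 3: The cut is at C3–C4 alone. It leads to the racemic dialdehyde 2-{1-[3,5-bis(benzyloxy)-4-methoxyphenyl]-2-oxoethoxy}-3,4,5,6-tetramethoxybenzaldehyde A6. A thiazolium-derived carbene would convert the ring A aldehyde of A6 into a Breslow intermediate that attacks the tethered aliphatic aldehyde. This would close ring C as racemic trans-2-[3,5-bis(benzyloxy)-4-methoxyphenyl]-3-hydroxy-5,6,7,8-tetramethoxychroman-4-one A7.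
- Merits: mild, thermal organocatalysis, and a direct entry to the 3-oxygenated chromanone.
- Weak points:
  - The ring A aldehyde of A6 is flanked on both sides and is electron rich, so the carbene is more likely to add to the aliphatic aldehyde. That aldehyde carries an aryloxy leaving group on its alpha carbon; elimination from its Breslow intermediate would cut the tether, and attack in the reverse sense would give the regioisomeric acyloin in which carbonyl and hydroxyl have changed places.
  - A6 is an enolisable alpha-aryloxy arylacetaldehyde that must be made by alkylating a hindered phenol.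
  - A7 still needs O-methylation and dehydrogenation before the debenzylation, and its two stereocentres are created only to be destroyed.
- Comparison: this road is better in needing no light. Against that, the chosen plan has stable partners, forms no stereocentres at any stage, and has fewer steps after the key bond is made.

Key step: step 7

Assumption: compounds 12, 13 and 14 are written as the Z isomers (aryl group trans to the carbonyl carbon), the thermodynamically preferred geometry. This alkene becomes the endocyclic C2=C3 bond in step 9, so a mixture of geometric isomers would serve equally.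

## Route

Step 1
Reactants: 1 1,2,3,4-tetramethoxybenzene
Product: 4 2,3,4,5-tetramethoxyphenol, via (2,3,4,5-tetramethoxyphenyl)lithium 2 (not isolated), via dimethyl (2,3,4,5-tetramethoxyphenyl)boronate 3 (not isolated)
Conditions: n-BuLi, TMEDA, THF, 0 °C; B(OMe)3, −78 °C → rt; AcOH, 30% aq H2O2, 0 °C → rt
Reagents that add atoms: hydrogen peroxide, OO (phenol oxygen of 4); n-butyllithium, [Li]CCCC (lithium of 2 only); trimethyl borate, COB(OC)OC (boron and two methoxy groups of 3 only)
Why: Directed ortho-lithiation of an aryl methyl ether, borylation and boronate oxidation (1,2-aryl shift from boron to oxygen); 1 has only one kind of ring C–H, so mono-lithiation is regiochemically unambiguous, and the mildly acidic peroxide should spare the electron-rich phenol.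

Step 2
Reactants: 4 2,3,4,5-tetramethoxyphenol
Product: 5 2,3,5-trimethoxy-1,4-benzoquinone
Conditions: PhI(OAc)2, MeCN/H2O (2:1), 0 °C
Reagents that add atoms: water, O (the new carbonyl oxygen para to the former phenol oxygen)
Why: Hypervalent-iodine oxidative dearomatisation of a para-methoxyphenol; water adds at the methoxy-bearing para carbon and the mixed ketal loses methanol to give the para-quinone, the usual outcome in aqueous acetonitrile, with the other three methoxy groups untouched.

Step 3
Reactants: 6 methyl 3,5-dihydroxy-4-methoxybenzoate
Product: 7 methyl 3,5-bis(benzyloxy)-4-methoxybenzoate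
Conditions: BnBr, K2CO3, DMF, 60 °C
Reagents that add atoms: benzyl bromide, BrCc1ccccc1
Why: Williamson etherification of two equivalent phenols; the ester is inert to carbonate in DMF.

Step 4
Reactants: 7 methyl 3,5-bis(benzyloxy)-4-methoxybenzoate
Product: 8 [3,5-bis(benzyloxy)-4-methoxyphenyl]methanol
Conditions: LiAlH4, THF, 0 °C → rt
Reagents that add atoms: none
Why: Hydride reduction of an aryl ester to the benzylic alcohol; aryl benzyl and methyl ethers are stable to LiAlH4.

Step 5
Reactants: 8 [3,5-bis(benzyloxy)-4-methoxyphenyl]methanol
Product: 9 3,5-bis(benzyloxy)-4-methoxybenzaldehyde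
Conditions: MnO2, CH2Cl2, rt
Reagents that add atoms: none
Why: Selective MnO2 oxidation of a benzylic alcohol, which stops at the aldehyde and leaves the benzyl ethers alone.

Step 6
Reactants: 9 3,5-bis(benzyloxy)-4-methoxybenzaldehyde; 10 1,1,2-trimethoxyethane (methoxyacetaldehyde dimethyl acetal)
Product: 12 (Z)-3-[3,5-bis(benzyloxy)-4-methoxyphenyl]-2-methoxyprop-2-enal, via methoxyacetaldehyde 11 (not isolated)
Conditions: 10, 0.1 M aq H2SO4 (cat.), 50 °C; the solution of 11 (3 equiv) added slowly to 9, aq NaOH, THF/MeOH, 0 °C → rt
Reagents that add atoms: water, O (carbonyl oxygen of 11 and hence of 12)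
Why: Acid-catalysed acetal hydrolysis followed by a Claisen–Schmidt crossed aldol condensation; 9 cannot enolise, slow addition of excess 11 limits its self-condensation, and E1cB dehydration should give the more stable Z alkene with the aryl group trans to the formyl group.

Step 7
Reactants: 5 2,3,5-trimethoxy-1,4-benzoquinone; 12 (Z)-3-[3,5-bis(benzyloxy)-4-methoxyphenyl]-2-methoxyprop-2-enal
Product: 13 (Z)-3-[3,5-bis(benzyloxy)-4-methoxyphenyl]-1-(2,5-dihydroxy-3,4,6-trimethoxyphenyl)-2-methoxyprop-2-en-1-one
Conditions: hν (450 nm LEDs), 5 (1.5 equiv), degassed PhCF3, Ar, 20 °C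
Reagents that add atoms: none
Why: Light of 450 nm is absorbed only by quinone 5, whose triplet abstracts the formyl hydrogen of 12, the most hydridic and among the weakest C–H bonds present, to give a semiquinone/acyl radical pair. The acyl radical then bonds to the one unsubstituted quinone carbon (by in-cage collapse or by addition to ground-state 5 and hydrogen return), forming C4–C4a, and enolisation of the resulting ene-dione gives the acylhydroquinone 13. The closest known reaction type is the photochemical acylation of 1,4-quinones with aldehydes (photo-Friedel–Crafts acylation), which is established for alpha,beta-unsaturated aldehydes. No ring is closed and no stereocentre is formed; the alkene should keep its Z geometry, and any isomerisation is harmless because step 9 turns this bond into the endocyclic C2=C3. Regiochemistry is secured by the substrate, since only attack at the single C–H carbon can rearomatise. Chemoselectivity requires hydrogen abstraction at the formyl group rather than at the benzylic methylenes or [2+2] addition to the alkene, which the hydridic formyl C–H, the hindered trisubstituted and formyl-conjugated alkene and the use of light that 12 does not absorb should favour; an unsaturated acyl radical also cannot lose CO. Product 13 is harder to oxidise than the hydroquinone of 5, so redox exchange with excess 5 should not drain it, and oxygen is excluded to protect both the acyl radical and 13. Should direct excitation of this donor-rich quinone be inefficient, (n-Bu4N)4W10O32 under 390 nm light can generate the same acyl radical for addition to ground-state 5.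

Step 8
Reactants: 13 (Z)-3-[3,5-bis(benzyloxy)-4-methoxyphenyl]-1-(2,5-dihydroxy-3,4,6-trimethoxyphenyl)-2-methoxyprop-2-en-1-one
Product: 14 (Z)-3-[3,5-bis(benzyloxy)-4-methoxyphenyl]-1-(2-hydroxy-3,4,5,6-tetramethoxyphenyl)-2-methoxyprop-2-en-1-one
Conditions: MeI (1.1 equiv), K2CO3, acetone, Ar, rt
Reagents that add atoms: iodomethane, CI
Why: Chemoselective Williamson O-methylation; the hydroxyl ortho to the ketone is held in a six-membered hydrogen-bonded chelate and is the classically unreactive one, so one equivalent of MeI should go to the free hydroxyl, and argon prevents autoxidation of the hydroquinone in base.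

Step 9
Reactants: 14 (Z)-3-[3,5-bis(benzyloxy)-4-methoxyphenyl]-1-(2-hydroxy-3,4,5,6-tetramethoxyphenyl)-2-methoxyprop-2-en-1-one
Product: 15 2-[3,5-bis(benzyloxy)-4-methoxyphenyl]-3,5,6,7,8-pentamethoxy-4H-chromen-4-one
Conditions: I2 (0.2 equiv), DMSO, 120 °C
Reagents that add atoms: none
Why: Iodine/DMSO oxidative cyclisation of a 2'-hydroxychalcone; the chelated phenol closes ring C by 6-endo oxa-Michael addition (O1–C2), iodination at C3 and loss of HI introduce the C2=C3 bond, and DMSO reoxidises HI so that iodine is catalytic.

Step 10
Reactants: 15 2-[3,5-bis(benzyloxy)-4-methoxyphenyl]-3,5,6,7,8-pentamethoxy-4H-chromen-4-one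
Product: 16 3',5'-dihydroxy-3,5,6,7,8,4'-hexamethoxyflavone [2-(3,5-dihydroxy-4-methoxyphenyl)-3,5,6,7,8-pentamethoxy-4H-chromen-4-one]
Conditions: H2 (1 atm), 10% Pd/C, EtOAc/MeOH, rt
Reagents that add atoms: none
Why: Catalytic hydrogenolysis of aryl benzyl ethers under neutral conditions; the tetrasubstituted, carbonyl-conjugated C2=C3 bond and the six methyl ethers should be untouched.

## Compound list

1 | 1,2,3,4-tetramethoxybenzene | COc1ccc(OC)c(OC)c1OC | starting material
2 | (2,3,4,5-tetramethoxyphenyl)lithium | [Li]c1cc(OC)c(OC)c(OC)c1OC | intermediate
3 | dimethyl (2,3,4,5-tetramethoxyphenyl)boronate | COB(OC)c1cc(OC)c(OC)c(OC)c1OC | intermediate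
4 | 2,3,4,5-tetramethoxyphenol | COc1cc(O)c(OC)c(OC)c1OC | intermediate
5 | 2,3,5-trimethoxy-1,4-benzoquinone | COC1=CC(=O)C(OC)=C(OC)C1=O | intermediate
6 | methyl 3,5-dihydroxy-4-methoxybenzoate | COC(=O)c1cc(O)c(OC)c(O)c1 | starting material
7 | methyl 3,5-bis(benzyloxy)-4-methoxybenzoate | COC(=O)c1cc(OCc2ccccc2)c(OC)c(OCc2ccccc2)c1 | intermediate
8 | [3,5-bis(benzyloxy)-4-methoxyphenyl]methanol | OCc1cc(OCc2ccccc2)c(OC)c(OCc2ccccc2)c1 | intermediate
9 | 3,5-bis(benzyloxy)-4-methoxybenzaldehyde | O=Cc1cc(OCc2ccccc2)c(OC)c(OCc2ccccc2)c1 | intermediate
10 | 1,1,2-trimethoxyethane (methoxyacetaldehyde dimethyl acetal) | COCC(OC)OC | starting material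
11 | methoxyacetaldehyde | COCC=O | intermediate
12 | (Z)-3-[3,5-bis(benzyloxy)-4-methoxyphenyl]-2-methoxyprop-2-enal | O=C/C(OC)=C/c1cc(OCc2ccccc2)c(OC)c(OCc2ccccc2)c1 | intermediate
13 | (Z)-3-[3,5-bis(benzyloxy)-4-methoxyphenyl]-1-(2,5-dihydroxy-3,4,6-trimethoxyphenyl)-2-methoxyprop-2-en-1-one | COc1c(O)c(OC)c(OC)c(O)c1C(=O)/C(OC)=C/c1cc(OCc2ccccc2)c(OC)c(OCc2ccccc2)c1 | intermediate
14 | (Z)-3-[3,5-bis(benzyloxy)-4-methoxyphenyl]-1-(2-hydroxy-3,4,5,6-tetramethoxyphenyl)-2-methoxyprop-2-en-1-one | COc1c(OC)c(OC)c(OC)c(O)c1C(=O)/C(OC)=C/c1cc(OCc2ccccc2)c(OC)c(OCc2ccccc2)c1 | intermediate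
15 | 2-[3,5-bis(benzyloxy)-4-methoxyphenyl]-3,5,6,7,8-pentamethoxy-4H-chromen-4-one | COc1c(-c2cc(OCc3ccccc3)c(OC)c(OCc3ccccc3)c2)oc2c(OC)c(OC)c(OC)c(OC)c2c1=O | intermediate
16 | 3',5'-dihydroxy-3,5,6,7,8,4'-hexamethoxyflavone | COc1c(O)cc(-c2oc3c(OC)c(OC)c(OC)c(OC)c3c(=O)c2OC)cc1O | target

## Step count and risks

Total step count: 10 steps. Longest linear sequence: 8 steps (6 → 7 → 8 → 9 → 12 → 13 → 14 → 15 → 16, steps 3 to 10). The ring A branch (steps 1 and 2) joins at step 7.

Least certain steps:

**Step 7 (key step).** What may go wrong: the three methoxy donors give the quinone triplet charge-transfer character, so hydrogen abstraction may be slow; abstraction at the four benzylic ether hydrogens may compete with abstraction at the formyl group; the radical pair may couple at oxygen instead of carbon; and the phenolic product may quench the triplet as it accumulates. Fallback: the radical coupling is given up for an ionic acylation of ring A. Starting from phenol 4, Friedel–Crafts acylation at its single free ring position (methoxyacetyl chloride, BF3·OEt2, CH2Cl2; O-acylation then Fries shift) would give 1-(2-hydroxy-3,4,5,6-tetramethoxyphenyl)-2-methoxyethan-1-one F1. Claisen–Schmidt condensation of this ketone with aldehyde 9 (KOH, EtOH) would form the C2–C3 bond and arrive at 14, where the route is rejoined.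

**Step 6.** What may go wrong: self-condensation of the small, enolisable aldehyde may outrun its crossed addition to the electron-rich and poorly soluble 9, giving low conversion. Fallback: the enal is built by olefination and redox adjustment. Starting from 9, Horner–Wadsworth–Emmons reaction with methyl 2-(dimethoxyphosphoryl)-2-methoxyacetate (NaH, THF) would give methyl (Z)-3-[3,5-bis(benzyloxy)-4-methoxyphenyl]-2-methoxyprop-2-enoate F2. Reduction with i-Bu2AlH (CH2Cl2, −78 °C) would give (Z)-3-[3,5-bis(benzyloxy)-4-methoxyphenyl]-2-methoxyprop-2-en-1-ol F3, and MnO2 oxidation of this allylic alcohol returns to 12.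

**Step 8.** What may go wrong: loss of chemoselectivity (methylation of the chelated hydroxyl as well), base-induced ring closure, or autoxidation of the hydroquinone under basic conditions. Fallback: the ring is closed before methylating, so that the chelated hydroxyl is consumed and only one hydroxyl is left. Starting from 13, NaOAc in refluxing EtOH under argon would give trans-2-[3,5-bis(benzyloxy)-4-methoxyphenyl]-6-hydroxy-3,5,7,8-tetramethoxychroman-4-one F4 as the racemate. I2 in DMSO would dehydrogenate it to 2-[3,5-bis(benzyloxy)-4-methoxyphenyl]-6-hydroxy-3,5,7,8-tetramethoxy-4H-chromen-4-one F5, and methylation of its only hydroxyl (MeI, K2CO3, acetone) gives 15.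

**Step 9.** What may go wrong: the reaction may stall after ring closure because the alpha-methoxy carbon is slow to iodinate; the electron-rich rings may be iodinated; and the HI formed may cleave the peri methyl ether or a benzyl ether. Fallback: ring closure is separated from dehydrogenation. Starting from 14, NaOAc in refluxing EtOH would give trans-2-[3,5-bis(benzyloxy)-4-methoxyphenyl]-3,5,6,7,8-pentamethoxychroman-4-one F6 as the racemate, and DDQ in refluxing dioxane would dehydrogenate it to 15 without any acid or iodine.

## Further compounds

F1 | step 7 | 1-(2-hydroxy-3,4,5,6-tetramethoxyphenyl)-2-methoxyethan-1-one | COCC(=O)c1c(O)c(OC)c(OC)c(OC)c1OC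
F2 | step 6 | methyl (Z)-3-[3,5-bis(benzyloxy)-4-methoxyphenyl]-2-methoxyprop-2-enoate | COC(=O)/C(OC)=C/c1cc(OCc2ccccc2)c(OC)c(OCc2ccccc2)c1
F3 | step 6 | (Z)-3-[3,5-bis(benzyloxy)-4-methoxyphenyl]-2-methoxyprop-2-en-1-ol | OC/C(OC)=C/c1cc(OCc2ccccc2)c(OC)c(OCc2ccccc2)c1
F4 | step 8 | trans-2-[3,5-bis(benzyloxy)-4-methoxyphenyl]-6-hydroxy-3,5,7,8-tetramethoxychroman-4-one (racemic; 2R,3R enantiomer drawn) | O=C1[C@H](OC)[C@@H](c2cc(OCc3ccccc3)c(OC)c(OCc3ccccc3)c2)Oc2c(OC)c(OC)c(O)c(OC)c21
F5 | step 8 | 2-[3,5-bis(benzyloxy)-4-methoxyphenyl]-6-hydroxy-3,5,7,8-tetramethoxy-4H-chromen-4-one | COc1c(-c2cc(OCc3ccccc3)c(OC)c(OCc3ccccc3)c2)oc2c(OC)c(OC)c(O)c(OC)c2c1=O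
F6 | step 9 | trans-2-[3,5-bis(benzyloxy)-4-methoxyphenyl]-3,5,6,7,8-pentamethoxychroman-4-one (racemic; 2R,3R enantiomer drawn) | O=C1[C@H](OC)[C@@H](c2cc(OCc3ccccc3)c(OC)c(OCc3ccccc3)c2)Oc2c(OC)c(OC)c(OC)c(OC)c21
A1 | alternative 1 | 2-[3,5-bis(benzyloxy)-4-methoxyphenyl]-3,4,5,6,7-pentamethoxy-1-benzofuran | COc1c(-c2cc(OCc3ccccc3)c(OC)c(OCc3ccccc3)c2)oc2c(OC)c(OC)c(OC)c(OC)c12
A2 | alternative 1 | 2-[3,5-bis(benzyloxy)-4-methoxyphenyl]-3-bromo-5,6,7,8-tetramethoxy-4H-chromen-4-one | O=c1c(Br)c(-c2cc(OCc3ccccc3)c(OC)c(OCc3ccccc3)c2)oc2c(OC)c(OC)c(OC)c(OC)c12
A3 | alternative 2 | 5,6,7,8-tetramethoxy-2,2-dimethyl-4H-1,3-benzodioxin-4-one | CC1(C)OC(=O)c2c(OC)c(OC)c(OC)c(OC)c2O1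
A4 | alternative 2 | 4-{(Z)-1-[3,5-bis(benzyloxy)-4-methoxyphenyl]-2-methoxyethenyl}morpholine | CO/C=C(\N1CCOCC1)c1cc(OCc2ccccc2)c(OC)c(OCc2ccccc2)c1
A5 | alternative 2 | 2-[3,5-bis(benzyloxy)-4-methoxyphenyl]-3,5,6,7,8-pentamethoxy-4H-chromen-4-one | COc1c(-c2cc(OCc3ccccc3)c(OC)c(OCc3ccccc3)c2)oc2c(OC)c(OC)c(OC)c(OC)c2c1=O
A6 | alternative 3 | 2-{1-[3,5-bis(benzyloxy)-4-methoxyphenyl]-2-oxoethoxy}-3,4,5,6-tetramethoxybenzaldehyde (racemic; R enantiomer drawn) | O=C[C@H](Oc1c(OC)c(OC)c(OC)c(OC)c1C=O)c1cc(OCc2ccccc2)c(OC)c(OCc2ccccc2)c1
A7 | alternative 3 | trans-2-[3,5-bis(benzyloxy)-4-methoxyphenyl]-3-hydroxy-5,6,7,8-tetramethoxychroman-4-one (racemic; 2R,3R enantiomer drawn) | O=C1[C@H](O)[C@@H](c2cc(OCc3ccccc3)c(OC)c(OCc3ccccc3)c2)Oc2c(OC)c(OC)c(OC)c(OC)c21
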